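## Retrosynthetic overview

1. Target (isochromene numbering O2, C1, C3, C4, C4a–C8a) ⇒ desilylation and dehydrative closure of the carbocycle (C4a–C5) onto the γ-pyrone carbonyl of an open-chain triketone butanoate.
2. Key disconnection C6–C7: the acyl anion equivalent (Breslow intermediate) of silyloxyacetaldehyde adds to the methyl ketone of a pyranonyl 1,2-dione. This joins two carbonyl carbons and sets the only stereocentre (C7, R).
3. 1,2-Dione ⇒ alkyne (RuO4 oxidation) ⇒ Sonogashira coupling of a 5-iodo-γ-pyrone with propyne.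
4. The pyran ring is bought, not built: maltol supplies O2, C1, C3, C4 (OMe), C4a and C8a; its 2-methyl group is extended by γ-alkylation.
5. Ring order: pyran ring (from maltol) first, carbocycle last (step 7).

Assumption: the facial selectivity of the aminoindanol triazolium catalyst with this new acceptor must be confirmed on the first run; the (5aS,10bR) salt is written, and its commercially available mirror image is used instead if it gives the S adduct.

## Route

Step 1
Reactants: 1 maltol (3-hydroxy-2-methyl-4H-pyran-4-one)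
Product: 2 3-methoxy-2-methyl-4H-pyran-4-one
Conditions: MeI, K2CO3, acetone, reflux
Reagents that add atoms: iodomethane, CI
Why: Williamson O-methylation of the acidic enolic hydroxyl of the 3-hydroxy-γ-pyrone is selective because there is no other nucleophilic site.

Step 2
Reactants: 2 3-methoxy-2-methyl-4H-pyran-4-one
Product: 3 5-iodo-3-methoxy-2-methyl-4H-pyran-4-one
Conditions: N-iodosuccinimide, TFA (30 mol %), MeCN, 60 °C, dark
Reagents that add atoms: N-iodosuccinimide, O=C1CCC(=O)N1I
Why: Electrophilic iodination of the vinylogous ester at its α-carbon goes to C5, the only unsubstituted position α to the carbonyl and β to the ring oxygen, while ipso attack at C3 is reversible and C6 is electrophilic.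

Step 3
Reactants: 3 5-iodo-3-methoxy-2-methyl-4H-pyran-4-one, 4 tert-butyl(2-iodoethoxy)dimethylsilane
Product: 6 2-{3-[(tert-butyldimethylsilyl)oxy]propyl}-5-iodo-3-methoxy-4H-pyran-4-one, via lithium dienolate 5 (not isolated)
Conditions: LiN(SiMe3)2, THF, −78 °C; then 4, DMPU, −78 → −20 °C
Reagents that add atoms: none
Why: Vinylogous (γ) deprotonation of the 2-methyl group gives extended enolate 5, which is C-alkylated at the exocyclic carbon by the primary iodide (SN2) so that the pyranone is restored, and the amide base does not touch the vinyl iodide.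

Step 4
Reactants: 6 2-{3-[(tert-butyldimethylsilyl)oxy]propyl}-5-iodo-3-methoxy-4H-pyran-4-one, 7 propyne
Product: 8 2-{3-[(tert-butyldimethylsilyl)oxy]propyl}-3-methoxy-5-(prop-1-yn-1-yl)-4H-pyran-4-one
Conditions: propyne (about 1 M in THF, excess), PdCl2(PPh3)2 (3 mol %), CuI (6 mol %), Et3N, THF, 23 °C
Reagents that add atoms: none
Why: Sonogashira coupling, in which the α-iodoenone adds oxidatively to zerovalent palladium and couples with the copper acetylide of propyne at room temperature without affecting the silyl ether.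

Step 5
Reactants: 8 2-{3-[(tert-butyldimethylsilyl)oxy]propyl}-3-methoxy-5-(prop-1-yn-1-yl)-4H-pyran-4-one
Product: 9 1-(6-{3-[(tert-butyldimethylsilyl)oxy]propyl}-5-methoxy-4-oxo-4H-pyran-3-yl)propane-1,2-dione
Conditions: RuCl3·xH2O (3 mol %), NaIO4 (2.5 equiv), NaHCO3, EtOAc/MeCN/H2O, 0 °C, 15 min
Reagents that add atoms: sodium periodate, [Na+].[O-]I(=O)(=O)=O
Why: Ruthenium tetroxide, made catalytically from RuCl3 and NaIO4, oxidises the internal alkyne to the 1,2-dione through a cyclic ruthenate ester faster than it attacks the deactivated pyranone double bonds, and the buffered two-phase medium and short time limit cleavage to the acid.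

Step 6
Reactants: 9 1-(6-{3-[(tert-butyldimethylsilyl)oxy]propyl}-5-methoxy-4-oxo-4H-pyran-3-yl)propane-1,2-dione, 10 [(tert-butyldimethylsilyl)oxy]acetaldehyde
Product: 12 (2R)-4-[(tert-butyldimethylsilyl)oxy]-1-(6-{3-[(tert-butyldimethylsilyl)oxy]propyl}-5-methoxy-4-oxo-4H-pyran-3-yl)-2-methyl-1,3-dioxobutan-2-yl butanoate, via benzoin adduct 11 (not isolated)
Conditions: 10 (1.5 equiv), (5aS,10bR)-2-(pentafluorophenyl)-5a,10b-dihydro-4H,6H-indeno[2,1-b][1,2,4]triazolo[4,3-d][1,4]oxazin-2-ium tetrafluoroborate (10 mol %), iPr2NEt (0.5 equiv), 4 Å MS, CH2Cl2, 0 → 23 °C; then butanoic anhydride, Et3N, DMAP, 0 → 23 °C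
Reagents that add atoms: butanoic anhydride, CCCC(=O)OC(=O)CCC
Why: Proposed new method: an asymmetric cross-benzoin reaction in which the triazolylidene carbene turns aldehyde 10 into a nucleophilic Breslow intermediate (acyl anion equivalent) that adds to the methyl ketone of 9, the more electrophilic and less hindered carbonyl because the other one is a deactivated vinylogous ester carbonyl, through a hydrogen-bonded transition state in which the indane wall of the catalyst shields one ketone face and so sets C7 as R, after which the tertiary alkoxide is trapped as the butanoate to prevent retro-benzoin; the closest known reaction type is the carbene-catalysed enantioselective cross-benzoin of aliphatic aldehydes with α-keto esters.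

Step 7
Reactants: 12 (2R)-4-[(tert-butyldimethylsilyl)oxy]-1-(6-{3-[(tert-butyldimethylsilyl)oxy]propyl}-5-methoxy-4-oxo-4H-pyran-3-yl)-2-methyl-1,3-dioxobutan-2-yl butanoate
Product: 15 (7R)-5-hydroxy-3-(3-hydroxypropyl)-4-methoxy-7-methyl-6,8-dioxo-7,8-dihydro-6H-isochromen-7-yl butanoate, via triflyloxypyrylium triflate 13 (not isolated), via bis-silyl azaphilone 14 (not isolated)
Conditions: Tf2O (1.1 equiv), 2,6-di-tert-butyl-4-methylpyridine (2.0 equiv), CH2Cl2, −78 → 23 °C; then HF·pyridine, THF, 0 → 23 °C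
Reagents that add atoms: none
Why: Proposed new method: triflic anhydride sulfonylates the most Lewis-basic oxygen (the γ-pyrone carbonyl) to give pyrylium 13, at whose C4 attack by the enol of the neighbouring silyloxymethyl ketone is the only productive event (six-membered ipso addition–elimination with loss of triflate and then of the C5 proton, whereas addition at the unsubstituted α-carbon is reversible), giving 14 with C7 untouched before HF·pyridine removes both silyl groups; the closest known reaction type is the condensation of 4-pyranones with C–H acids through 4-acyloxy- or 4-sulfonyloxypyrylium salts to give 4-ylidene-4H-pyrans.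

## Compound list

1 | maltol (3-hydroxy-2-methyl-4H-pyran-4-one) | CC1=C(O)C(=O)C=CO1 | starting material
2 | 3-methoxy-2-methyl-4H-pyran-4-one | COC1=C(C)OC=CC1=O | intermediate
3 | 5-iodo-3-methoxy-2-methyl-4H-pyran-4-one | COC1=C(C)OC=C(I)C1=O | intermediate
4 | tert-butyl(2-iodoethoxy)dimethylsilane | CC(C)(C)[Si](C)(C)OCCI | starting material
5 | lithium 5-iodo-3-methoxy-2-methylidene-2H-pyran-4-olate | C=C1OC=C(I)C(O[Li])=C1OC | intermediate
6 | 2-{3-[(tert-butyldimethylsilyl)oxy]propyl}-5-iodo-3-methoxy-4H-pyran-4-one | COC1=C(CCCO[Si](C)(C)C(C)(C)C)OC=C(I)C1=O | intermediate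
7 | propyne | CC#C | starting material
8 | 2-{3-[(tert-butyldimethylsilyl)oxy]propyl}-3-methoxy-5-(prop-1-yn-1-yl)-4H-pyran-4-one | COC1=C(CCCO[Si](C)(C)C(C)(C)C)OC=C(C#CC)C1=O | intermediate
9 | 1-(6-{3-[(tert-butyldimethylsilyl)oxy]propyl}-5-methoxy-4-oxo-4H-pyran-3-yl)propane-1,2-dione | COC1=C(CCCO[Si](C)(C)C(C)(C)C)OC=C(C(=O)C(C)=O)C1=O | intermediate
10 | [(tert-butyldimethylsilyl)oxy]acetaldehyde | O=CCO[Si](C)(C)C(C)(C)C | starting material
11 | (2R)-4-[(tert-butyldimethylsilyl)oxy]-1-(6-{3-[(tert-butyldimethylsilyl)oxy]propyl}-5-methoxy-4-oxo-4H-pyran-3-yl)-2-hydroxy-2-methylbutane-1,3-dione | O[C@@](C)(C(=O)CO[Si](C)(C)C(C)(C)C)C(=O)C1=COC(CCCO[Si](C)(C)C(C)(C)C)=C(OC)C1=O | intermediate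
12 | (2R)-4-[(tert-butyldimethylsilyl)oxy]-1-(6-{3-[(tert-butyldimethylsilyl)oxy]propyl}-5-methoxy-4-oxo-4H-pyran-3-yl)-2-methyl-1,3-dioxobutan-2-yl butanoate | CCCC(=O)O[C@@](C)(C(=O)CO[Si](C)(C)C(C)(C)C)C(=O)C1=COC(CCCO[Si](C)(C)C(C)(C)C)=C(OC)C1=O | intermediate
13 | 3-[(2R)-2-(butanoyloxy)-4-[(tert-butyldimethylsilyl)oxy]-2-methyl-3-oxobutanoyl]-6-{3-[(tert-butyldimethylsilyl)oxy]propyl}-5-methoxy-4-[(trifluoromethanesulfonyl)oxy]pyrylium trifluoromethanesulfonate | CCCC(=O)O[C@@](C)(C(=O)CO[Si](C)(C)C(C)(C)C)C(=O)c1c[o+]c(CCCO[Si](C)(C)C(C)(C)C)c(OC)c1OS(=O)(=O)C(F)(F)F.[O-]S(=O)(=O)C(F)(F)F | intermediate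
14 | (7R)-5-[(tert-butyldimethylsilyl)oxy]-3-{3-[(tert-butyldimethylsilyl)oxy]propyl}-4-methoxy-7-methyl-6,8-dioxo-7,8-dihydro-6H-isochromen-7-yl butanoate | CCCC(=O)O[C@]1(C)C(=O)C2=COC(CCCO[Si](C)(C)C(C)(C)C)=C(OC)C2=C(O[Si](C)(C)C(C)(C)C)C1=O | intermediate
15 | (7R)-5-hydroxy-3-(3-hydroxypropyl)-4-methoxy-7-methyl-6,8-dioxo-7,8-dihydro-6H-isochromen-7-yl butanoate | CCCC(=O)O[C@]1(C)C(=O)C2=COC(CCCO)=C(OC)C2=C(O)C1=O | target

## Step count and risks

Total steps: 7. Longest linear sequence: 7 (maltol to target).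

**Step 7 (carbocycle closure), most likely to fail.** The enol may add to the doubly activated C1 of the 3-acylpyranone instead of C4a and then open the pyran ring. The fallback sets out from 12 and comes back at 14. It replaces oxygen activation by the classical sulfur leaving-group route to 4-ylidene pyrans. Lawesson's reagent (THF, 45 °C) converts the γ-pyrone carbonyl selectively into the pyran-4-thione F1. MeOTf (CH2Cl2, 0 °C) methylates sulfur to give the 4-(methylsulfanyl)pyrylium triflate F2. 2,6-Lutidine then triggers ipso substitution at C4a by the ketone enol with loss of methanethiol to give 14, which is desilylated with HF·pyridine as in step 7.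

**Step 6 (cross-benzoin on the pyranonyl dione).** The Breslow intermediate or the carbene may add to C1 of the pyranone (Stetter-type), or the enantioselectivity may be low with the new acceptor. The fallback sets out from 6 and 10 and comes back at 12. It moves the carbene step to the established aldehyde/α-keto ester class and attaches the pyranone afterwards. Pyruvic acid and ethanethiol (DCC, DMAP) give S-ethyl 2-oxopropanethioate F3. The same triazolium catalyst couples 10 with F3 to the thioester adduct F4, which is acylated in the same flask with butanoic anhydride to the butanoate F5. Zinc dust with LiCl inserts into iodide 6 to give the pyranonylzinc iodide F6. Fukuyama coupling of F5 with F6 (PdCl2(PPh3)2, THF/toluene, 23 °C) gives 12; steps 4 and 5 are then not needed.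

**Step 5 (alkyne to 1,2-dione).** Over-oxidation to the carboxylic acid or attack on the electron-rich pyranone enol ether is possible. The fallback sets out from 6 and comes back at 9, and it also replaces step 4. Carbonylative Stille coupling of 6 with tributyl(1-ethoxyvinyl)stannane (CO 1 atm, Pd(PPh3)4, dioxane, 80 °C) gives the 2-ethoxy enone F7. Mild hydrolysis (oxalic acid on wet silica gel, CH2Cl2, 23 °C) then gives 9.

## Further compounds

F1 | step 7 | (2R)-4-[(tert-butyldimethylsilyl)oxy]-1-(6-{3-[(tert-butyldimethylsilyl)oxy]propyl}-5-methoxy-4-thioxo-4H-pyran-3-yl)-2-methyl-1,3-dioxobutan-2-yl butanoate | CCCC(=O)O[C@@](C)(C(=O)CO[Si](C)(C)C(C)(C)C)C(=O)C1=COC(CCCO[Si](C)(C)C(C)(C)C)=C(OC)C1=S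
F2 | step 7 | 3-[(2R)-2-(butanoyloxy)-4-[(tert-butyldimethylsilyl)oxy]-2-methyl-3-oxobutanoyl]-6-{3-[(tert-butyldimethylsilyl)oxy]propyl}-5-methoxy-4-(methylsulfanyl)pyrylium trifluoromethanesulfonate | CCCC(=O)O[C@@](C)(C(=O)CO[Si](C)(C)C(C)(C)C)C(=O)c1c[o+]c(CCCO[Si](C)(C)C(C)(C)C)c(OC)c1SC.[O-]S(=O)(=O)C(F)(F)F
F3 | step 6 | S-ethyl 2-oxopropanethioate | CCSC(=O)C(C)=O
F4 | step 6 | S-ethyl (2S)-4-[(tert-butyldimethylsilyl)oxy]-2-hydroxy-2-methyl-3-oxobutanethioate | O[C@@](C)(C(=O)CO[Si](C)(C)C(C)(C)C)C(=O)SCC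
F5 | step 6 | S-ethyl (2S)-2-(butanoyloxy)-4-[(tert-butyldimethylsilyl)oxy]-2-methyl-3-oxobutanethioate | CCCC(=O)O[C@@](C)(C(=O)CO[Si](C)(C)C(C)(C)C)C(=O)SCC
F6 | step 6 | (6-{3-[(tert-butyldimethylsilyl)oxy]propyl}-5-methoxy-4-oxo-4H-pyran-3-yl)zinc iodide | COC1=C(CCCO[Si](C)(C)C(C)(C)C)OC=C([Zn]I)C1=O
F7 | step 5 | 2-{3-[(tert-butyldimethylsilyl)oxy]propyl}-5-(2-ethoxyprop-2-enoyl)-3-methoxy-4H-pyran-4-one | COC1=C(CCCO[Si](C)(C)C(C)(C)C)OC=C(C(=O)C(=C)OCC)C1=O
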